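## Structural features

The target, 7-hydroxy-3,5,6,8-tetramethoxy-2-(4-methoxyphenyl)-4H-chromen-4-one, is a flavone: benzo ring A is fused through C4a–C8a to 4-pyranone ring C, and the 4-methoxyphenyl ring B sits on C2. It has no stereocentres, so nothing has to be set or guarded against epimerisation. Ring A is hexasubstituted: five contiguous oxygens (O1 at C8a, OMe at C8, OH at C7, OMe at C6 and C5) and the acyl carbon C4 at C4a; C3 carries a further methoxy group. The fragile points are the single free, acidic hydroxyl at C7, the C5 methoxy group peri to the C4 carbonyl (the first ether to fall to Lewis acids), the electron-rich ring A with para-related C5/C8 ethers (prone to oxidation to a quinone) and C2 of the pyranone (open to nucleophiles). The real difficulty is not the skeleton but telling the ring A oxygens apart and bringing in the C3 oxygen. Ring A is mirror-symmetric about the C4a···C7 axis, except that one oxygen flanking C4a is the ring oxygen O1 and the other is the C5 methoxy oxygen. The key step uses two features: C4 lies between C4a and the C3=C2–aryl unit, so it can be carbon monoxide inserted between an aryl iodide at C4a and an arylalkyne; and the two ethers flanking that iodide are equivalent until one becomes O1, so closing O1–C2 desymmetrises ring A without a regiochemical choice.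

## Logic of the disconnections

16 from 15. The O7–acyl bond is cut last. O7–H is the most acidic hydroxyl, so it stays capped while O3 is methylated. The cut changes no skeleton but makes the precursor fully protected. The forward step must remove an aryl ester without touching five methyl ethers or opening ring C, which calls for mild alkoxide transesterification.

15 from 14. The O3–CH3 bond is cut. In 14 the C3 hydroxyl is the only free hydroxyl, so the forward methylation has no selectivity problem. The only demand is that the ester on O7 survives carbonate in an aprotic solvent.

14 from 11. The C3–O bond is cut. C3 enters as the terminal alkyne carbon of 8 and so arrives as C–H. It is the most acidic C–H of 11 (vinylic, next to the C4 carbonyl), so deprotonation, borylation and oxidation can convert it to C–OH. The forward step needs a base that deprotonates faster than it attacks the hindered ester or adds to C2.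

11 from 6, 7 and 8 (key disconnection). Three bonds are cut: C4a–C4, C4–C3 and O1–C2. This removes ring C, detaches ring B and takes out the carbonyl carbon as 7. What remains is the hexasubstituted iodoarene 6, which has a mirror plane through C–I and C–O(acyl). The two methoxy groups flanking iodine in 6 are equivalent: one becomes O1, the other stays as the C5 methoxy group, so 11 already has O5 methylated and O7 protected. A precursor with three identical acid-labile ethers at the future O1, O5 and O7 would instead give a 5,7-diol. That would cost two extra steps (selective protection of O7, methylation of the chelated O5), and its preparation would need a carcinogenic alkylating agent and a double copper-mediated methoxylation. The precursor is therefore redesigned in its oxygen substituents only; the bonds formed are unchanged. The forward step must favour carbonylative over direct coupling at a doubly ortho-substituted iodide, unmask exactly one of the two flanking oxygens (by chelation to the new ketone) and close 6-endo.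

6 from 5. The C–I bond is cut. 5 has a single ring C–H, flanked by two methoxy groups, so iodination has no regiochemical choice. It must not oxidise the electron-rich ring.

5 from 4. The O–acyl bond is cut. The acyl group has no α-hydrogen and a hindered carbonyl, so it should survive BCl3, the palladium/CO/amine stage and a lithium amide at low temperature. It also makes the ring less prone to oxidation than a free phenol.

4 from 1. The aryl C–O bond is cut. 1 is commercial and already holds four of the five ring A oxygens as methyl ethers. Its two C–H positions are equivalent, each between two methoxy groups, so mono-metalation gives a single aryl anion. The forward step must stop at mono-functionalisation and oxidise C–B to C–O without oxidising the phenol further. 7 and 8 are commercial.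

## Other disconnections considered

Alternative 1: The cut is C4a–C5 of ring A, opening the benzene ring to the open-chain trioxo ester A1, which already carries methoxy groups at C2 and C4 and ends in a methoxyacetyl group. The forward key step would be a magnesium-alkoxide-mediated Claisen cyclisation (C6 carbanion onto the C1 ester carbon) and enolisation to the acylphloroglucinol A2.
- In its favour: it follows polyketide logic, builds the fully oxygenated ring from acyclic pieces and needs no transition metal or toxic gas. It is better than the chosen plan in one respect: the future C3 oxygen is present from the start, so no late C–H oxidation is needed.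
- Against it: A1 is a sensitive poly-β-carbonyl compound with two labile methoxy-bearing methines, and its assembly would take several sequential acylations. The Claisen mode competes with aldol closure (C2 onto C7) and with O-acylation to pyranones, and chelation control of that partition is hard to predict for this chain.
- Structure: the step makes one skeletal bond and ring A only. Ring C and ring B must still be added by aroylation and cyclodehydration, and A2 has three free hydroxyls, so the O5/O7 differentiation returns. The chosen key step makes three bonds and leaves no such problem.
- Mechanism: in the chosen plan every bond has only one possible site; here the site of ring closure is a real variable.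
- Step economy: chain assembly plus at least five steps after A2 exceeds the seven steps of the chosen route. On the use of symmetry to obtain a single regioisomer of ring A the two plans are equal.

Alternative 2: The cut is O1–C8a. The precursor is the diaryl diketone A3, whose ring A has a C–H at the future C8a. The forward key step would be constant-current anodic oxidation (carbon anode, undivided cell, fluorinated alcohol with a pyridine base and an ammonium electrolyte), in which the enol oxygen attacks that carbon to give A4.
- In its favour: A4 has every methyl ether in place, including those at C3 and C5, and is one deprotection from the target. After the key step this is better than the chosen plan, which needs three steps. The oxidant is electric current, and the diketone comes from classical ester condensation.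
- Against it: the ring to be oxidised has para-related methoxy groups at C5 and C8, the classic pattern for anodic conversion to quinones or quinone ketals. The benzylic ether is a second oxidisable site. Dehydrogenative C–O closure of a diketone enol onto such a ring is a less certain mechanism than the coupling and chelation chemistry of the chosen plan.
- Structure: A3 needs an unsymmetrical, pentasubstituted aryl ketone with O7 already differentiated and one C–H left. It has no symmetric precursor, so the steps saved after the key step would be spent before it.
- Step economy: at best equal to the chosen route, with a riskier key step that forms one bond instead of three.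

Alternative 3: The cut is C4–C4a and O1–C2, giving the symmetric triol A5 and the α-methoxy aroylacetate A6. The forward key step would be a Mentzer fusion at about 250 °C: C-acylation at the only free ring carbon and cyclodehydration to A7.
- In its favour: it is convergent, metal-free and forms two bonds and ring C in one operation. Only one regioisomer can form because A5 is symmetric; in this it is the equal of the chosen plan. It is better in delivering the C3 methoxy group with A6.
- Against it: A5 is not a stock compound, is very air-sensitive and would need about four steps of its own. The neat pyrolysis is harsh for such an electron-rich triol, acylation must occur between two hydroxyls, and a coumarin-forming pathway competes.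
- Structure and end-game: A7 has free 5- and 7-hydroxyls, so O7 must be protected, the chelated O5 methylated and O7 freed. That is three steps after the key step, the same count as in the chosen plan.
- Step economy: roughly four steps to A5, the fusion and three more, against seven in the chosen route, with the key step under far less control.

Key step: step 4

Assumption: the target is read as achiral 7-hydroxy-3,5,6,8-tetramethoxy-2-(4-methoxyphenyl)-4H-chromen-4-one with the free hydroxyl between the C6 and C8 methoxy groups; no structural correction is needed, and 1, 7 and 8 are taken as commercial.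

## Route

Step 1
Reactants: 1 1,2,4,5-tetramethoxybenzene
Product: 4 2,3,5,6-tetramethoxyphenol, via (2,3,5,6-tetramethoxyphenyl)lithium 2 (not isolated), via dimethyl (2,3,5,6-tetramethoxyphenyl)boronate 3 (not isolated)
Conditions: n-BuLi (1.1 equiv), TMEDA, THF, 0 °C to rt; B(OMe)3, −78 °C to rt; AcOH, 30% H2O2, 0 °C to rt
Reagents that add atoms: hydrogen peroxide, OO
Why: Directed ortho-metalation at one of the two equivalent C–H positions, each flanked by two methoxy groups, should give a single aryllithium; borylation and peroxide oxidation of the arylboronate (aryl migration from boron to oxygen) then give the phenol, and a second metalation of the anionic ring is disfavoured.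

Step 2
Reactants: 4 2,3,5,6-tetramethoxyphenol
Product: 5 2,3,5,6-tetramethoxyphenyl 2,2-dimethylpropanoate
Conditions: PivCl, Et3N, DMAP (cat.), CH2Cl2, 0 °C to rt
Reagents that add atoms: pivaloyl chloride, CC(C)(C)C(Cl)=O
Why: DMAP-catalysed O-acylation of the hindered phenol; the pivalate has no α-hydrogen and a shielded carbonyl, so it should tolerate BCl3, the carbonylation and a lithium amide at −78 °C, and it tempers the oxidation sensitivity of the ring.

Step 3
Reactants: 5 2,3,5,6-tetramethoxyphenyl 2,2-dimethylpropanoate
Product: 6 4-iodo-2,3,5,6-tetramethoxyphenyl 2,2-dimethylpropanoate
Conditions: NIS (1.1 equiv), TFA (cat.), MeCN, 0 °C to rt, dark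
Reagents that add atoms: N-iodosuccinimide, O=C1CCC(=O)N1I
Why: Electrophilic aromatic iodination at the only ring C–H, activated by two ortho methoxy groups, so no regiochemical choice exists; the mild acid-activated iodine source is chosen to avoid oxidative demethylation.

Step 4
Reactants: 6 4-iodo-2,3,5,6-tetramethoxyphenyl 2,2-dimethylpropanoate; 7 carbon monoxide; 8 1-ethynyl-4-methoxybenzene
Product: 11 5,6,8-trimethoxy-2-(4-methoxyphenyl)-4-oxo-4H-chromen-7-yl 2,2-dimethylpropanoate, via ynone 9 (not isolated), via ortho-hydroxy ynone 10 (not isolated)
Conditions: PdCl2(PPh3)2 (5 mol%), Et3N, CO (10 bar), toluene, 80 °C, copper-free; aqueous wash, switch to CH2Cl2 without purification; BCl3 (1.2 equiv), −78 to 0 °C; MeOH, 40 °C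
Reagents that add atoms: none
Why: The divalent palladium precatalyst is reduced in situ to zerovalent palladium, which inserts into the C–I bond of 6; CO insertion into the congested aryl–palladium bond gives the aroyl complex, and amine-assisted, copper-free transfer of the alkynyl group of 8 with reductive elimination forms ynone 9 (C4a–C4 and C4–C3), the closest known reaction type being the carbonylative Sonogashira coupling of aryl iodides. BCl3 then binds the ketone oxygen and one of the two equivalent flanking methoxy oxygens in a six-membered chelate, and chloride removes that methyl group as chloromethane, the known chelation-controlled demethylation of ortho-methoxy aryl ketones; methanolysis of the boron chelate frees phenol 10 and generates HCl. Under this acid the phenol oxygen adds to the alkyne carbon bearing the 4-methoxyphenyl group in a 6-endo-dig oxa-Michael closure (O1–C2), the known acid-mediated cyclisation of 2-hydroxyaryl ynones to flavones, which forms ring C without creating a stereocentre. Carbonylative over direct coupling is secured by CO pressure, the absence of copper and the two ortho substituents, which slow alkynyl transfer to the aryl–palladium species but not to the less hindered aroyl complex. Mono-demethylation at one position is secured by chelation (only the two ketone-flanking ethers can chelate, they are equivalent, and the boron is locked once the first is cleaved), by stoichiometry and by low temperature, while the pivalate, the ring B ether and the non-chelated ring A ethers are poor ligands for the single equivalent of BCl3. Flavone over aurone (6-endo over 5-exo) is secured by the acidic medium and the cation-stabilising 4-methoxyphenyl terminus, and a chloride or methanol adduct of the ynone, should it form first, can only close to the same six-membered ring by addition–elimination. The methoxy group that is not cleaved becomes the C5 methoxy group of the target, so no later differentiation of O5 from O7 is needed.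

Step 5
Reactants: 11 5,6,8-trimethoxy-2-(4-methoxyphenyl)-4-oxo-4H-chromen-7-yl 2,2-dimethylpropanoate
Product: 14 3-hydroxy-5,6,8-trimethoxy-2-(4-methoxyphenyl)-4-oxo-4H-chromen-7-yl 2,2-dimethylpropanoate, via 3-lithiochromenone 12 (not isolated), via chromen-3-ylboronate 13 (not isolated)
Conditions: LiN(iPr)2 (1.3 equiv), THF, −78 °C; B(OMe)3, −78 to 0 °C; AcOH, 30% H2O2, 0 °C to rt
Reagents that add atoms: hydrogen peroxide, OO
Why: C3–H is the most acidic C–H (vinylic, α to the C4 carbonyl, whose oxygen holds the lithium), so deprotonation, borylation and peroxide oxidation should give the flavonol, a known route from flavones to 3-hydroxyflavones; the hindered, non-enolisable pivalate should not be attacked by the bulky amide at −78 °C, and the acidic oxidation leaves the ester intact.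

Step 6
Reactants: 14 3-hydroxy-5,6,8-trimethoxy-2-(4-methoxyphenyl)-4-oxo-4H-chromen-7-yl 2,2-dimethylpropanoate
Product: 15 3,5,6,8-tetramethoxy-2-(4-methoxyphenyl)-4-oxo-4H-chromen-7-yl 2,2-dimethylpropanoate
Conditions: MeI, K2CO3, acetone, reflux
Reagents that add atoms: iodomethane, CI
Why: Williamson O-methylation of the only free hydroxyl; the aryl pivalate should be stable to carbonate in dry acetone, so O7 cannot be methylated.

Step 7
Reactants: 15 3,5,6,8-tetramethoxy-2-(4-methoxyphenyl)-4-oxo-4H-chromen-7-yl 2,2-dimethylpropanoate
Product: 16 7-hydroxy-3,5,6,8-tetramethoxy-2-(4-methoxyphenyl)-4H-chromen-4-one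
Conditions: NaOMe (1.5 equiv), MeOH, 0 °C to rt; AcOH
Reagents that add atoms: none
Why: Alkoxide transesterification of the aryl ester; the 7-phenoxide, a vinylogous carboxylate, is a good leaving group, and methyl ethers and the 3-methoxypyranone should be inert to methoxide at room temperature.

## Compound list

1 | 1,2,4,5-tetramethoxybenzene | COc1cc(OC)c(OC)cc1OC | starting material
2 | (2,3,5,6-tetramethoxyphenyl)lithium | [Li]c1c(OC)c(OC)cc(OC)c1OC | intermediate (not isolated)
3 | dimethyl (2,3,5,6-tetramethoxyphenyl)boronate | COB(OC)c1c(OC)c(OC)cc(OC)c1OC | intermediate (not isolated)
4 | 2,3,5,6-tetramethoxyphenol | COc1cc(OC)c(OC)c(O)c1OC | intermediate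
5 | 2,3,5,6-tetramethoxyphenyl 2,2-dimethylpropanoate | COc1cc(OC)c(OC)c(OC(=O)C(C)(C)C)c1OC | intermediate
6 | 4-iodo-2,3,5,6-tetramethoxyphenyl 2,2-dimethylpropanoate | COc1c(I)c(OC)c(OC)c(OC(=O)C(C)(C)C)c1OC | intermediate
7 | carbon monoxide | [C-]#[O+] | starting material
8 | 1-ethynyl-4-methoxybenzene | C#Cc1ccc(OC)cc1 | starting material
9 | 2,3,5,6-tetramethoxy-4-[3-(4-methoxyphenyl)prop-2-ynoyl]phenyl 2,2-dimethylpropanoate | COc1ccc(cc1)C#CC(=O)c1c(OC)c(OC)c(OC(=O)C(C)(C)C)c(OC)c1OC | intermediate (not isolated)
10 | 3-hydroxy-2,5,6-trimethoxy-4-[3-(4-methoxyphenyl)prop-2-ynoyl]phenyl 2,2-dimethylpropanoate | COc1ccc(cc1)C#CC(=O)c1c(O)c(OC)c(OC(=O)C(C)(C)C)c(OC)c1OC | intermediate (not isolated)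
11 | 5,6,8-trimethoxy-2-(4-methoxyphenyl)-4-oxo-4H-chromen-7-yl 2,2-dimethylpropanoate | COc1ccc(cc1)-c1cc(=O)c2c(OC)c(OC)c(OC(=O)C(C)(C)C)c(OC)c2o1 | intermediate
12 | [5,6,8-trimethoxy-2-(4-methoxyphenyl)-4-oxo-7-(pivaloyloxy)-4H-chromen-3-yl]lithium | COc1ccc(cc1)-c1oc2c(OC)c(OC(=O)C(C)(C)C)c(OC)c(OC)c2c(=O)c1[Li] | intermediate (not isolated)
13 | dimethyl [5,6,8-trimethoxy-2-(4-methoxyphenyl)-4-oxo-7-(pivaloyloxy)-4H-chromen-3-yl]boronate | COc1ccc(cc1)-c1oc2c(OC)c(OC(=O)C(C)(C)C)c(OC)c(OC)c2c(=O)c1B(OC)OC | intermediate (not isolated)
14 | 3-hydroxy-5,6,8-trimethoxy-2-(4-methoxyphenyl)-4-oxo-4H-chromen-7-yl 2,2-dimethylpropanoate | COc1ccc(cc1)-c1oc2c(OC)c(OC(=O)C(C)(C)C)c(OC)c(OC)c2c(=O)c1O | intermediate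
15 | 3,5,6,8-tetramethoxy-2-(4-methoxyphenyl)-4-oxo-4H-chromen-7-yl 2,2-dimethylpropanoate | COc1ccc(cc1)-c1oc2c(OC)c(OC(=O)C(C)(C)C)c(OC)c(OC)c2c(=O)c1OC | intermediate
16 | 7-hydroxy-3,5,6,8-tetramethoxy-2-(4-methoxyphenyl)-4H-chromen-4-one | COc1ccc(-c2oc3c(OC)c(O)c(OC)c(OC)c3c(=O)c2OC)cc1 | target

## Step count and least certain steps

Total step count: 7. Longest linear sequence: 7 steps (1 to 16); 7 and 8 enter at step 4.

Step 4 (key step). The most likely failure is erosion of chemoselectivity in the ether-cleavage stage: cleavage of a second, crowded methyl ether, or incomplete demethylation. The cause is that the four adjacent ring A ethers can also bind BCl3 pairwise. A lesser risk is slow oxidative addition into the doubly ortho-substituted, electron-rich C–I bond; this would be met with a wide-bite-angle diphosphine on Pd(OAc)2 and higher CO pressure. The fallback sets out from 9, isolated after the palladium stage, and changes the ring closure from Lewis-acid demethylation to electrophile-induced cyclisation. ICl in CH2Cl2 at −78 °C should activate the alkyne; the flanking methoxy oxygen would then close 6-endo and lose its methyl group to chloride, giving 3-iodo-5,6,8-trimethoxy-2-(4-methoxyphenyl)-4-oxo-4H-chromen-7-yl 2,2-dimethylpropanoate F1. Iodine–magnesium exchange with iPrMgCl·LiCl in THF at −40 °C would give chloro[5,6,8-trimethoxy-2-(4-methoxyphenyl)-4-oxo-7-(pivaloyloxy)-4H-chromen-3-yl]magnesium F2. B(OMe)3 would convert this to 13, and AcOH/H2O2 would give 14, where the fallback rejoins the route; step 5 is then not needed.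

Step 5. The most likely failure is decay of the 3-lithio species by β-elimination of the C8a phenoxide (ring opening back to an ynone), or attack of the amide base on the ester. Both become competitive if the anion is not trapped quickly at −78 °C. The fallback sets out from 11 and replaces deprotonation by electrophilic oxygen transfer. Dimethyldioxirane in acetone/CH2Cl2 at 0 °C to rt should epoxidise the C2=C3 bond to the racemic cis-fused 2,3-epoxide 3,5,6-trimethoxy-1a-(4-methoxyphenyl)-7-oxo-7,7a-dihydro-1aH-oxireno[2,3-b]chromen-4-yl 2,2-dimethylpropanoate F3. Catalytic p-TsOH in CH2Cl2 should open it at the aryl-bearing carbon with loss of the C3 proton to give 14, where the fallback rejoins the route.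

Step 1. The most likely failure is incomplete or double metalation of the electron-rich arene, or air oxidation of the very electron-rich free phenol during the peroxide work-up. The fallback sets out from 1 and puts the halogen in first. Two-fold electrophilic iodination with ICl in CH2Cl2 should give 1,4-diiodo-2,3,5,6-tetramethoxybenzene F4. Mono iodine–lithium exchange with n-BuLi (1.0 equiv, THF, −78 °C), B(OMe)3 and AcOH/H2O2 in one flask should give 4-iodo-2,3,5,6-tetramethoxyphenol F5, which is less oxidation-prone than 4. Acylation with PivCl/Et3N/DMAP would give 6, where the fallback rejoins the route; steps 2 and 3 are then not needed.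

## Further compounds

F1 | step 4 | 3-iodo-5,6,8-trimethoxy-2-(4-methoxyphenyl)-4-oxo-4H-chromen-7-yl 2,2-dimethylpropanoate | COc1ccc(cc1)-c1oc2c(OC)c(OC(=O)C(C)(C)C)c(OC)c(OC)c2c(=O)c1I
F2 | step 4 | chloro[5,6,8-trimethoxy-2-(4-methoxyphenyl)-4-oxo-7-(pivaloyloxy)-4H-chromen-3-yl]magnesium | COc1ccc(cc1)-c1oc2c(OC)c(OC(=O)C(C)(C)C)c(OC)c(OC)c2c(=O)c1[Mg]Cl
F3 | step 5 | 3,5,6-trimethoxy-1a-(4-methoxyphenyl)-7-oxo-7,7a-dihydro-1aH-oxireno[2,3-b]chromen-4-yl 2,2-dimethylpropanoate (racemic, cis-fused; one enantiomer drawn) | COc1ccc(cc1)[C@@]12O[C@@H]1C(=O)c1c(OC)c(OC)c(OC(=O)C(C)(C)C)c(OC)c1O2
F4 | step 1 | 1,4-diiodo-2,3,5,6-tetramethoxybenzene | COc1c(I)c(OC)c(OC)c(I)c1OC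
F5 | step 1 | 4-iodo-2,3,5,6-tetramethoxyphenol | COc1c(I)c(OC)c(OC)c(O)c1OC
A1 | alternative 1 | methyl 2,4,8-trimethoxy-3,5,7-trioxooctanoate (stereochemically labile mixture) | COCC(=O)CC(=O)C(OC)C(=O)C(OC)C(=O)OC
A2 | alternative 1 | 2-methoxy-1-(2,4,6-trihydroxy-3,5-dimethoxyphenyl)ethanone | COCC(=O)c1c(O)c(OC)c(O)c(OC)c1O
A3 | alternative 2 | 1-[4-(benzyloxy)-2,3,5-trimethoxyphenyl]-2-methoxy-3-(4-methoxyphenyl)propane-1,3-dione (racemic) | COc1ccc(cc1)C(=O)C(OC)C(=O)c1cc(OC)c(OCc2ccccc2)c(OC)c1OC
A4 | alternative 2 | 7-(benzyloxy)-3,5,6,8-tetramethoxy-2-(4-methoxyphenyl)-4H-chromen-4-one | COc1ccc(-c2oc3c(OC)c(OCc4ccccc4)c(OC)c(OC)c3c(=O)c2OC)cc1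
A5 | alternative 3 | 2,4-dimethoxybenzene-1,3,5-triol | COc1c(O)cc(O)c(OC)c1O
A6 | alternative 3 | ethyl 2-methoxy-3-(4-methoxyphenyl)-3-oxopropanoate (racemic) | CCOC(=O)C(OC)C(=O)c1ccc(OC)cc1
A7 | alternative 3 | 5,7-dihydroxy-3,6,8-trimethoxy-2-(4-methoxyphenyl)-4H-chromen-4-one | COc1ccc(-c2oc3c(OC)c(O)c(OC)c(O)c3c(=O)c2OC)cc1
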